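Ring A (C1–C5, C10; labdane numbering) is disconnected at C4–C5 and reconnected at C4–C10, which turns it into the 1,2,2-trimethylcyclopentane of camphoric acid with C5 as an exocyclic carbinol. In the key step ionisation at C5 makes the CMe2 carbon C4 migrate from the quaternary C10 to C5, so the cyclopentane grows into ring A, and the tertiary C10 cation is trapped by a (Z)-allylsilane, closing ring B and leaving the C8 exocyclic methylene; C5, C9 and C10 are set together. The precursor is a cyclopentyl carbinol with an open allylsilane chain. Syn-carbocupration of a butynoate then builds the (Z)-enoate side chain.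

Key step: step 7

Remark: atom numbers are labdane numbers (ring A = C1–C5 and C10, ring B = C5–C10, C17 = methylene carbon, side chain C11–C16); (1R,3S)-camphoric anhydride and (2R)-2-methylbutanoic acid are taken as commercial.

Step 1
Reactants: 1 (1R,3S)-camphoric anhydride; 2 N-hydroxypyridine-2-thione sodium salt
Product: 4 (1R)-1,2,2-trimethylcyclopentane-1-carboxylic acid, via Barton ester carboxylate 3 (not isolated)
Conditions: 2, THF, 0 °C to rt, dark; then t-BuSH, hν (tungsten lamp), rt; 1 M HCl work-up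
Reagents that add atoms: none
Why: Barton reductive decarboxylation: the thiohydroxamate should open the anhydride at the less hindered acyl carbon on the secondary ring carbon, and the radical chain with t-BuSH then replaces that carboxyl by hydrogen, while the quaternary stereocentre (the later C10) takes no part and keeps its (R) configuration.

Step 2
Reactants: 4 (1R)-1,2,2-trimethylcyclopentane-1-carboxylic acid
Product: 6 1-[(1R)-1,2,2-trimethylcyclopentyl]prop-2-en-1-one, via acid chloride 5 (not isolated)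
Conditions: (COCl)2, DMF (cat.), CH2Cl2, 0 °C to rt; then CH2=CHSnBu3, Pd2(dba)3 (2 mol %), tri(2-furyl)phosphine, THF, 40 °C
Reagents that add atoms: tributyl(vinyl)stannane, C=C[Sn](CCCC)(CCCC)CCCC
Why: Stille acylation (palladium-catalysed coupling of an acid chloride with a vinylstannane) should give the vinyl ketone without over-addition, because no carbonyl-attacking organometallic is present; the stereocentre is not touched.

Step 3
Reactants: 6 1-[(1R)-1,2,2-trimethylcyclopentyl]prop-2-en-1-one; 7 2,3-dihydrofuran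
Product: 10 3-(4,5-dihydrofuran-2-yl)-1-[(1R)-1,2,2-trimethylcyclopentyl]propan-1-one, via 5-lithio-2,3-dihydrofuran 8 (not isolated), via lithium bis(4,5-dihydrofuran-2-yl)cuprate 9 (not isolated)
Conditions: 7, t-BuLi, THF, −78 to 0 °C; CuI (0.5 equiv), −40 °C; then 6, −78 °C; aq. NH4Cl/NH3 (pH 9)
Reagents that add atoms: none
Why: Conjugate (1,4-) addition of a Gilman cuprate: the α-lithiated cyclic enol ether is transferred to the terminal carbon of the enone, forming the C7–C8 bond, while the tert-alkyl ketone is too hindered for 1,2-addition.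

Step 4
Reactants: 10 3-(4,5-dihydrofuran-2-yl)-1-[(1R)-1,2,2-trimethylcyclopentyl]propan-1-one
Product: 11 (1R)-3-(4,5-dihydrofuran-2-yl)-1-[(1R)-1,2,2-trimethylcyclopentyl]propan-1-ol
Conditions: (S)-2-methyl-CBS-oxazaborolidine (20 mol %), catecholborane, toluene, −40 °C; MeOH, then 1 M NaOH
Reagents that add atoms: none
Why: Corey–Bakshi–Shibata reduction: with the tert-alkyl group as the large and the CH2 chain as the small substituent, the (S)-oxazaborolidine should deliver hydride to the face that gives the (R)-carbinol at C5 under catalyst control, and catecholborane leaves the enol ether untouched.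

Step 5
Reactants: 11 (1R)-3-(4,5-dihydrofuran-2-yl)-1-[(1R)-1,2,2-trimethylcyclopentyl]propan-1-ol
Product: 12 (1R,4Z)-4-[(trimethylsilyl)methyl]-1-[(1R)-1,2,2-trimethylcyclopentyl]hept-4-ene-1,7-diol
Conditions: Me3SiCH2MgCl (4 equiv), NiCl2(PPh3)2 (10 mol %), toluene/THF, 80 °C; aq. NH4Cl
Reagents that add atoms: (trimethylsilyl)methylmagnesium chloride, C[Si](C)(C)C[Mg]Cl
Why: Nickel-catalysed Kumada-type ring-opening coupling of a 5-alkyl-2,3-dihydrofuran: the vinylic C–O bond is replaced by C–CH2SiMe3 with retention, so the silylmethyl group ends cis to the hydroxyethyl arm (4Z) and the allylsilane should form as a single alkene isomer.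

Step 6
Reactants: 12 (1R,4Z)-4-[(trimethylsilyl)methyl]-1-[(1R)-1,2,2-trimethylcyclopentyl]hept-4-ene-1,7-diol
Product: 13 (1R,4Z)-7-bromo-4-[(trimethylsilyl)methyl]-1-[(1R)-1,2,2-trimethylcyclopentyl]hept-4-en-1-ol
Conditions: CBr4 (1.1 equiv), PPh3 (1.15 equiv), CH2Cl2, −20 to 0 °C
Reagents that add atoms: carbon tetrabromide, BrC(Br)(Br)Br
Why: Appel reaction: the primary alcohol should be brominated selectively, since the alkoxyphosphonium of the neopentylic secondary carbinol cannot be displaced in an SN2 process at this temperature.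

Step 7
Reactants: 13 (1R,4Z)-7-bromo-4-[(trimethylsilyl)methyl]-1-[(1R)-1,2,2-trimethylcyclopentyl]hept-4-en-1-ol
Product: 15 (1R,4aR,8aR)-1-(2-bromoethyl)-5,5,8a-trimethyl-2-methylidenedecahydronaphthalene, via secondary triflate 14 (not isolated)
Conditions: Tf2O (1.2 equiv), 2,6-di-tert-butyl-4-methylpyridine (3 equiv), CH2Cl2, −78 °C, then to −20 °C; aq. NaHCO3
Reagents that add atoms: none
Why: Proposed new method: the neopentylic triflate 14 should ionise with participation of the C4–C10 bond, which lies anti to C5–OTf, so that C4 (the CMe2 carbon) shifts from C10 to C5 with inversion at C5 and the strained 1,2,2-trimethylcyclopentane becomes the cyclohexane ring A with a tertiary cation at C10; C9 of the (Z)-allylsilane then adds to C10 and the β-silyl cation at C8 loses Me3Si+ to leave the C8=C17 methylene. The closest known reaction types are the solvolytic Wagner–Meerwein ring expansion of (1-methylcyclopentyl)carbinyl sulfonates and the allylsilane-terminated cation–olefin cyclisation of monocyclic cyclohexyl (cyclogeranyl-type) cations to trans-decalins; their union in one cascade is the new element. Ring A is not closed but enlarged by the 1,2-alkyl shift, and ring B closes in a 6-endo-trig mode on the allylsilane through a chair transition state. C5 follows from the CBS-set carbinol by inversion, C10 from capture anti to the migrated C4 (for the (R,R) diastereomer 13 this coincides with the chair that keeps the C5 tether equatorial and gives the trans ring fusion), and C9 from the alkene geometry (C7 trans to C11, side chain equatorial). The step needs migration of C4 rather than of C1 or the methyl group and C–C capture faster than proton loss: the first is secured by the higher migratory aptitude of the tert-alkyl carbon and the relief of strain between the vicinal quaternary centres, the second by the tethered, highly nucleophilic allylsilane and the non-nucleophilic hindered base, while direct 5-endo attack at the neopentylic C5 is geometrically disfavoured.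

Step 8
Reactants: 16 tert-butyldimethyl(prop-2-yn-1-yloxy)silane
Product: 18 tert-butyl 4-[(tert-butyldimethylsilyl)oxy]but-2-ynoate, via lithium acetylide 17 (not isolated)
Conditions: n-BuLi, THF, −78 °C; then Boc2O, −78 to 0 °C; aq. NH4Cl
Reagents that add atoms: di-tert-butyl dicarbonate, CC(C)(C)OC(=O)OC(=O)OC(C)(C)C
Why: Acylation of a lithium acetylide with Boc2O is a standard route to tert-butyl ynoates; no stereocentre is involved.

Step 9
Reactants: 15 (1R,4aR,8aR)-1-(2-bromoethyl)-5,5,8a-trimethyl-2-methylidenedecahydronaphthalene; 18 tert-butyl 4-[(tert-butyldimethylsilyl)oxy]but-2-ynoate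
Product: 21 tert-butyl (2Z)-3-{[(tert-butyldimethylsilyl)oxy]methyl}-5-[(1R,4aR,8aR)-5,5,8a-trimethyl-2-methylidenedecahydronaphthalen-1-yl]pent-2-enoate, via Grignard reagent 19 (not isolated), via alkylcopper reagent 20 (not isolated)
Conditions: Mg, THF, 40 °C; CuBr·SMe2 (1.0 equiv), THF, −40 °C; then 18, −78 °C; aq. NH4Cl at −78 °C
Reagents that add atoms: none
Why: syn-Carbocupration (conjugate addition of an alkylcopper–MgBr2 reagent to an ynoate): alkyl group and copper add to the same side, and protonation of the configurationally stable α-cuprio enoate at −78 °C with retention should leave the alkyl chain trans and the CH2OTBS group cis to the ester (2Z).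

Step 10
Reactants: 21 tert-butyl (2Z)-3-{[(tert-butyldimethylsilyl)oxy]methyl}-5-[(1R,4aR,8aR)-5,5,8a-trimethyl-2-methylidenedecahydronaphthalen-1-yl]pent-2-enoate
Product: 22 tert-butyl (2Z)-3-(hydroxymethyl)-5-[(1R,4aR,8aR)-5,5,8a-trimethyl-2-methylidenedecahydronaphthalen-1-yl]pent-2-enoate
Conditions: HF·pyridine, pyridine, THF, 0 °C
Reagents that add atoms: none
Why: Fluoride-induced desilylation under buffered conditions should free the primary alcohol, and the tert-butyl ester is too hindered to close to the butenolide at 0 °C.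

Step 11
Reactants: 22 tert-butyl (2Z)-3-(hydroxymethyl)-5-[(1R,4aR,8aR)-5,5,8a-trimethyl-2-methylidenedecahydronaphthalen-1-yl]pent-2-enoate; 23 (2R)-2-methylbutanoic acid
Product: 24 tert-butyl (2Z)-3-({[(2R)-2-methylbutanoyl]oxy}methyl)-5-[(1R,4aR,8aR)-5,5,8a-trimethyl-2-methylidenedecahydronaphthalen-1-yl]pent-2-enoate
Conditions: EDC·HCl, DMAP (cat.), CH2Cl2, 0 °C to rt
Reagents that add atoms: none
Why: Steglich esterification (carbodiimide/DMAP) of the primary allylic alcohol; the α-stereocentre of the simple alkyl acid should not epimerise under these conditions.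

Step 12
Reactants: 24 tert-butyl (2Z)-3-({[(2R)-2-methylbutanoyl]oxy}methyl)-5-[(1R,4aR,8aR)-5,5,8a-trimethyl-2-methylidenedecahydronaphthalen-1-yl]pent-2-enoate
Product: 26 (2Z)-3-({[(2R)-2-methylbutanoyl]oxy}methyl)-5-[(1R,4aR,8aR)-5,5,8a-trimethyl-2-methylidenedecahydronaphthalen-1-yl]pent-2-enoic acid, via trimethylsilyl ester 25 (not isolated)
Conditions: TMSOTf, 2,6-lutidine, CH2Cl2, 0 °C; then pH 5 phosphate buffer/THF
Reagents that add atoms: none
Why: Silyl triflate-mediated tert-butyl ester cleavage (O-silylation, E1 loss of isobutene under lutidine buffering, hydrolysis of the silyl ester on work-up) avoids protic acid, so that the exocyclic alkene and the allylic ester should survive.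

Compound list
1 | (1R,5S)-1,8,8-trimethyl-3-oxabicyclo[3.2.1]octane-2,4-dione ((1R,3S)-camphoric anhydride) | C[C@]12CC[C@H](C(=O)OC1=O)C2(C)C | starting material
2 | sodium 2-thioxopyridin-1(2H)-olate (N-hydroxypyridine-2-thione sodium salt) | [Na+].[O-]N1C=CC=CC1=S | starting material
3 | sodium (1R,3S)-1,2,2-trimethyl-3-{[(2-thioxopyridin-1(2H)-yl)oxy]carbonyl}cyclopentane-1-carboxylate | C[C@]1(CC[C@H](C(=O)ON2C=CC=CC2=S)C1(C)C)C(=O)[O-].[Na+] | intermediate
4 | (1R)-1,2,2-trimethylcyclopentane-1-carboxylic acid | C[C@]1(CCCC1(C)C)C(=O)O | intermediate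
5 | (1R)-1,2,2-trimethylcyclopentane-1-carbonyl chloride | C[C@]1(CCCC1(C)C)C(=O)Cl | intermediate
6 | 1-[(1R)-1,2,2-trimethylcyclopentyl]prop-2-en-1-one | C[C@]1(CCCC1(C)C)C(=O)C=C | intermediate
7 | 2,3-dihydrofuran | C1CC=CO1 | starting material
8 | 5-lithio-2,3-dihydrofuran | [Li]C1=CCCO1 | intermediate
9 | lithium bis(4,5-dihydrofuran-2-yl)cuprate | [Li+].C1CC=C(O1)[Cu-]C1=CCCO1 | intermediate
10 | 3-(4,5-dihydrofuran-2-yl)-1-[(1R)-1,2,2-trimethylcyclopentyl]propan-1-one | C[C@]1(CCCC1(C)C)C(=O)CCC1=CCCO1 | intermediate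
11 | (1R)-3-(4,5-dihydrofuran-2-yl)-1-[(1R)-1,2,2-trimethylcyclopentyl]propan-1-ol | C[C@]1(CCCC1(C)C)[C@H](O)CCC1=CCCO1 | intermediate
12 | (1R,4Z)-4-[(trimethylsilyl)methyl]-1-[(1R)-1,2,2-trimethylcyclopentyl]hept-4-ene-1,7-diol | C[C@]1(CCCC1(C)C)[C@H](O)CC/C(C[Si](C)(C)C)=C/CCO | intermediate
13 | (1R,4Z)-7-bromo-4-[(trimethylsilyl)methyl]-1-[(1R)-1,2,2-trimethylcyclopentyl]hept-4-en-1-ol | C[C@]1(CCCC1(C)C)[C@H](O)CC/C(C[Si](C)(C)C)=C/CCBr | intermediate
14 | (1R,4Z)-7-bromo-4-[(trimethylsilyl)methyl]-1-[(1R)-1,2,2-trimethylcyclopentyl]hept-4-en-1-yl trifluoromethanesulfonate | C[C@]1(CCCC1(C)C)[C@H](OS(=O)(=O)C(F)(F)F)CC/C(C[Si](C)(C)C)=C/CCBr | intermediate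
15 | (1R,4aR,8aR)-1-(2-bromoethyl)-5,5,8a-trimethyl-2-methylidenedecahydronaphthalene | C=C1CC[C@@H]2C(C)(C)CCC[C@@]2(C)[C@@H]1CCBr | intermediate
16 | tert-butyldimethyl(prop-2-yn-1-yloxy)silane | C#CCO[Si](C)(C)C(C)(C)C | starting material
17 | {3-[(tert-butyldimethylsilyl)oxy]prop-1-yn-1-yl}lithium | [Li]C#CCO[Si](C)(C)C(C)(C)C | intermediate
18 | tert-butyl 4-[(tert-butyldimethylsilyl)oxy]but-2-ynoate | CC(C)(C)OC(=O)C#CCO[Si](C)(C)C(C)(C)C | intermediate
19 | {2-[(1R,4aR,8aR)-5,5,8a-trimethyl-2-methylidenedecahydronaphthalen-1-yl]ethyl}magnesium bromide | C=C1CC[C@@H]2C(C)(C)CCC[C@@]2(C)[C@@H]1CC[Mg]Br | intermediate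
20 | {2-[(1R,4aR,8aR)-5,5,8a-trimethyl-2-methylidenedecahydronaphthalen-1-yl]ethyl}copper | C=C1CC[C@@H]2C(C)(C)CCC[C@@]2(C)[C@@H]1CC[Cu] | intermediate
21 | tert-butyl (2Z)-3-{[(tert-butyldimethylsilyl)oxy]methyl}-5-[(1R,4aR,8aR)-5,5,8a-trimethyl-2-methylidenedecahydronaphthalen-1-yl]pent-2-enoate | C=C1CC[C@@H]2C(C)(C)CCC[C@@]2(C)[C@@H]1CC/C(=C/C(=O)OC(C)(C)C)CO[Si](C)(C)C(C)(C)C | intermediate
22 | tert-butyl (2Z)-3-(hydroxymethyl)-5-[(1R,4aR,8aR)-5,5,8a-trimethyl-2-methylidenedecahydronaphthalen-1-yl]pent-2-enoate | C=C1CC[C@@H]2C(C)(C)CCC[C@@]2(C)[C@@H]1CC/C(=C/C(=O)OC(C)(C)C)CO | intermediate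
23 | (2R)-2-methylbutanoic acid | CC[C@@H](C)C(=O)O | starting material
24 | tert-butyl (2Z)-3-({[(2R)-2-methylbutanoyl]oxy}methyl)-5-[(1R,4aR,8aR)-5,5,8a-trimethyl-2-methylidenedecahydronaphthalen-1-yl]pent-2-enoate | C=C1CC[C@@H]2C(C)(C)CCC[C@@]2(C)[C@@H]1CC/C(=C/C(=O)OC(C)(C)C)COC(=O)[C@H](C)CC | intermediate
25 | trimethylsilyl (2Z)-3-({[(2R)-2-methylbutanoyl]oxy}methyl)-5-[(1R,4aR,8aR)-5,5,8a-trimethyl-2-methylidenedecahydronaphthalen-1-yl]pent-2-enoate | C=C1CC[C@@H]2C(C)(C)CCC[C@@]2(C)[C@@H]1CC/C(=C/C(=O)O[Si](C)(C)C)COC(=O)[C@H](C)CC | intermediate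
26 | (2Z)-3-({[(2R)-2-methylbutanoyl]oxy}methyl)-5-[(1R,4aR,8aR)-5,5,8a-trimethyl-2-methylidenedecahydronaphthalen-1-yl]pent-2-enoic acid (CNP0176758.1) | C=C1CC[C@@H]2C(C)(C)CCC[C@@]2(C)[C@@H]1CC/C(=C/C(=O)O)COC(=O)[C@H](C)CC | target

Total step count: 12. Longest linear sequence: 11 steps (steps 1–7 and 9–12); step 8 is a one-step side branch.

Steps most likely to fail

1. Step 7 (Proposed new method). What may go wrong: loss of a proton from the ring-expanded C10 cation before ring B closes, a competing shift of C1 or of the methyl group, or attack of Tf2O on the allylsilane. The fallback uses known reactions only and carries out ring expansion and ring B closure as two separate operations; it sets out from 6 and comes back at 15. Hydrobromination of enone 6 (HBr, Et2O, 0 °C) should give 3-bromo-1-[(1R)-1,2,2-trimethylcyclopentyl]propan-1-one F1. CBS reduction as in step 4 should give (1R)-3-bromo-1-[(1R)-1,2,2-trimethylcyclopentyl]propan-1-ol F2, and MsCl/Et3N its methanesulfonate, (1R)-3-bromo-1-[(1R)-1,2,2-trimethylcyclopentyl]propyl methanesulfonate F3. Buffered methanolysis (MeOH, 2,6-lutidine, 50 °C) is a classical solvolytic Wagner–Meerwein ring expansion in a molecule without a π-nucleophile and should trap the C10 cation as the tertiary methyl ether (2R)-2-(2-bromoethyl)-1-methoxy-1,3,3-trimethylcyclohexane F4 (both C1 epimers serve). Alkylation of 5-lithio-2,3-dihydrofuran 8 with F4 should give 5-{2-[(1R)-2-methoxy-2,6,6-trimethylcyclohexyl]ethyl}-2,3-dihydrofuran F5. The nickel-catalysed ring-opening coupling of step 5 should give (3Z)-6-[(1R)-2-methoxy-2,6,6-trimethylcyclohexyl]-4-[(trimethylsilyl)methyl]hex-3-en-1-ol F6, and Appel bromination (1R)-1-{(3Z)-6-bromo-3-[(trimethylsilyl)methyl]hex-3-en-1-yl}-2-methoxy-2,6,6-trimethylcyclohexane F7. SnCl4 (CH2Cl2, −78 °C) then ionises the tertiary ether, and the allylsilane should close ring B to 15.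

2. Step 10. What may go wrong: cyclisation of the freed (Z)-γ-hydroxy ester to the butenolide with loss of the tert-butyl group during desilylation or the following acylation. The fallback needs neither an ester protecting group nor a free cis-hydroxy ester; it sets out from 15 and comes back at 26. Grignard reagent 19 is added to the chloromagnesium alkoxide of propargyl alcohol with catalytic CuI (alkoxide-directed anti-carbomagnesiation), and the vinylmagnesium is quenched with I2. This should give (2Z)-3-iodo-2-{2-[(1R,4aR,8aR)-5,5,8a-trimethyl-2-methylidenedecahydronaphthalen-1-yl]ethyl}prop-2-en-1-ol F8. Steglich esterification with 23 should give (2Z)-3-iodo-2-{2-[(1R,4aR,8aR)-5,5,8a-trimethyl-2-methylidenedecahydronaphthalen-1-yl]ethyl}prop-2-en-1-yl (2R)-2-methylbutanoate F9. Palladium-catalysed hydroxycarbonylation (Pd(OAc)2, PPh3, CO 1 atm, KOAc, H2O/DMF, 50 °C), which proceeds with retention at the vinyl iodide, should give 26.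

3. Step 1. What may go wrong: attack of the thiohydroxamate at the wrong carbonyl of the anhydride, or a poor radical chain in the presence of the free carboxylate, so that the wrong carboxyl group is lost or none at all. The fallback takes its regiocontrol from the faster saponification of the secondary ester; it sets out from 1 and comes back at 4. Methanolysis of 1 (NaOMe, MeOH) followed by MeI should give dimethyl (1R,3S)-1,2,2-trimethylcyclopentane-1,3-dicarboxylate F10. KOH (1 equiv) in aqueous MeOH should hydrolyse only the unhindered secondary ester to (1S,3R)-3-(methoxycarbonyl)-2,2,3-trimethylcyclopentane-1-carboxylic acid F11. Classical Barton decarboxylation through the acid chloride should give methyl (1R)-1,2,2-trimethylcyclopentane-1-carboxylate F12, and saponification of the hindered ester (KOH, ethylene glycol, 150 °C; no α-hydrogen, so no epimerisation) should give 4.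

Further compounds
F1 | step 7 | 3-bromo-1-[(1R)-1,2,2-trimethylcyclopentyl]propan-1-one | C[C@]1(CCCC1(C)C)C(=O)CCBr
F2 | step 7 | (1R)-3-bromo-1-[(1R)-1,2,2-trimethylcyclopentyl]propan-1-ol | C[C@]1(CCCC1(C)C)[C@H](O)CCBr
F3 | step 7 | (1R)-3-bromo-1-[(1R)-1,2,2-trimethylcyclopentyl]propyl methanesulfonate | C[C@]1(CCCC1(C)C)[C@H](OS(C)(=O)=O)CCBr
F4 | step 7 | (2R)-2-(2-bromoethyl)-1-methoxy-1,3,3-trimethylcyclohexane | COC1(C)CCCC(C)(C)[C@H]1CCBr
F5 | step 7 | 5-{2-[(1R)-2-methoxy-2,6,6-trimethylcyclohexyl]ethyl}-2,3-dihydrofuran | COC1(C)CCCC(C)(C)[C@H]1CCC1=CCCO1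
F6 | step 7 | (3Z)-6-[(1R)-2-methoxy-2,6,6-trimethylcyclohexyl]-4-[(trimethylsilyl)methyl]hex-3-en-1-ol | COC1(C)CCCC(C)(C)[C@H]1CC/C(C[Si](C)(C)C)=C/CCO
F7 | step 7 | (1R)-1-{(3Z)-6-bromo-3-[(trimethylsilyl)methyl]hex-3-en-1-yl}-2-methoxy-2,6,6-trimethylcyclohexane | COC1(C)CCCC(C)(C)[C@H]1CC/C(C[Si](C)(C)C)=C/CCBr
F8 | step 10 | (2Z)-3-iodo-2-{2-[(1R,4aR,8aR)-5,5,8a-trimethyl-2-methylidenedecahydronaphthalen-1-yl]ethyl}prop-2-en-1-ol | C=C1CC[C@@H]2C(C)(C)CCC[C@@]2(C)[C@@H]1CC/C(=C/I)CO
F9 | step 10 | (2Z)-3-iodo-2-{2-[(1R,4aR,8aR)-5,5,8a-trimethyl-2-methylidenedecahydronaphthalen-1-yl]ethyl}prop-2-en-1-yl (2R)-2-methylbutanoate | C=C1CC[C@@H]2C(C)(C)CCC[C@@]2(C)[C@@H]1CC/C(=C/I)COC(=O)[C@H](C)CC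
F10 | step 1 | dimethyl (1R,3S)-1,2,2-trimethylcyclopentane-1,3-dicarboxylate | C[C@]1(CC[C@H](C(=O)OC)C1(C)C)C(=O)OC
F11 | step 1 | (1S,3R)-3-(methoxycarbonyl)-2,2,3-trimethylcyclopentane-1-carboxylic acid | C[C@]1(CC[C@H](C(=O)O)C1(C)C)C(=O)OC
F12 | step 1 | methyl (1R)-1,2,2-trimethylcyclopentane-1-carboxylate | C[C@]1(CCCC1(C)C)C(=O)OC
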